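5 questions stand here, and I want to answer them with one quantity read from one earlier run.

common to all: reagent 1.04 M

| charge | substrate | temperature | remark | time |
|---|---|---|---|---|
| elm | 0.40 M | 110 °C | run made earlier |  |
| spring | 0.80 M |  | at 110 °C until 2.0 h, from then on at 80 °C | 3.0 h |
| dusk | 0.80 M | 110 °C |  | 3.0 h |
| summer | 0.80 M | 95 °C |  | 3.0 h |
| autumn | 0.80 M | 80 °C |  | 3.0 h |

* which flask leads in amount of target, in percent of the substrate charged ("all alike" within 1.5 percentage points) (spring / dusk / summer / autumn / all alike)
* how much target is there at the end, in percent of the substrate charged: spring
* how much target is there at the end, in percent of the substrate charged: dusk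
* how much target is there at the end, in percent of the substrate charged: summer
* how much target is there at the end, in percent of the substrate charged: autumn

- the numbers in the tables scatter by 0.3 percentage points (one standard deviation)
- the earlier runs do not show what temperature does; that part of a forecast is a guess

elm run (percent of the substrate charged)

| time / min | target / % | substrate / % |
|---|---|---|
| 4.00 | 16.3 | 53.1 |
| 6.00 | 20.0 | 41.9 |
| 10.0 | 24.8 | 27.6 |
| 15.0 | 28.5 | 18.0 |
| 25.0 | 31.1 | 8.0 |
| 40.0 | 32.6 | 2.1 |
| 50.0 | 32.8 | 1.8 |

(each reading ± 0.3 percentage points)

I read the elm table downward in logarithms. The log10 of the substrate falls by 0.275 in the first 4.00 min, but by 0.538 over the 15.0 min from 10.0 min to 25.0 min. As read, the slope has dropped by a factor of 1.92. A pseudo-first-order flask with steady reagent would give a straight line, so something in elm is changing, and the reagent is my suspect.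

Now I read target against substrate consumed. The ratio reads 0.348 in the first row and 0.334 in the last, so the rest of the consumed substrate in elm goes where I cannot read it. The last row reads 32.8%, and I take that reading as elm's plateau.

The new flasks hold twice the substrate of elm on the same reagent. I therefore carry the equivalents, [reagent]/[substrate] at the start: 2.60 in elm and 1.30 in the new flasks. Their log10 values are 0.415 and 0.114.

One run shows no slope of yield against equivalents, so I bet on a slope of 1 in logarithms: target at the plateau goes in proportion to the equivalents. That gives 16.4% for spring, dusk, summer and autumn alike. What temperature does is a guess, and I add nothing for it.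

The forecast says all alike, with 31%, 31%, 31% and 30% for spring, dusk, summer and autumn, on the ground that “the yield looks set by a fixed branching ratio”.

The flasks give 18.1%, 17.9%, 18.8% and 18.8% in that order, and the answer is all alike. My reckoning lies 1.5 percentage points below dusk.

    substrate + 2 reagent → side product A (k = 0.799 M⁻² h⁻¹, Ea = 84.0 kJ mol⁻¹)
    substrate + target → side product B (k = 0.430 M⁻¹ h⁻¹, Ea = 99.0 kJ mol⁻¹)
    substrate + reagent → target (k = 0.335 M⁻¹ h⁻¹, Ea = 94.0 kJ mol⁻¹)
    (constants at 80 °C)

In dusk at 0.108 h, target is made 2.32 times as fast as it is used up, each step taken net. In dusk the path from substrate + target to side product B has 94% of its turnover up to the asked time behind it by 1.50 h, and at 30.0 h dusk holds 17.9% of target.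

The neighbour flask is dusk with 0.62 M of reagent, which makes the equivalents 0.775, and my proportion gives 9.78%. The computed neighbour flask holds 4.36%, less than the proportion.

The numbers in the tables are calculated for an exercise; noise was put on by code.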